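Assumption: the SMILES has no stereodescriptor and the molecule has no stereocentre; the tri-ortho-oxygenated biaryl axis is taken as not configurationally fixed, so the target is made as the one achiral compound drawn.

**Retrosynthetic overview**
- The target is a genistein(C-8)–(C-3′)daidzein biaryl; the last step is global O-demethylation of its tetramethyl ether.
- The biaryl bond comes from a Suzuki–Miyaura coupling of 8-iodo-tri-O-methylgenistein with a daidzein-type 3′-pinacol boronate.
- Genistein fragment: rings A, B and C are bought intact as genistein, which is permethylated and then iodinated at C-8.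
- Daidzein fragment: ring A from resorcinol and ring B from 3-bromo-4-methoxyphenylacetic acid; ring C is closed in a one-pot acylation/formylation–cyclisation, then Br is exchanged for Bpin.
- Order of ring formation: ring C of the daidzein unit first, the biaryl bond last.

**Route**

Step 1
Reactants: 1 genistein (5,7-dihydroxy-3-(4-hydroxyphenyl)-4H-chromen-4-one)
Product: 2 5,7-dimethoxy-3-(4-methoxyphenyl)-4H-chromen-4-one
Conditions: MeI (6 equiv), K2CO3 (6 equiv), DMF, 60 °C, 16 h
Reagents that add atoms: iodomethane (MeI), CI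
Why: Williamson O-methylation of all three phenols, with excess MeI and heat forcing the hydrogen-bonded 5-OH; no stereocentre is involved.

Step 2
Reactants: 2 5,7-dimethoxy-3-(4-methoxyphenyl)-4H-chromen-4-one
Product: 3 8-iodo-5,7-dimethoxy-3-(4-methoxyphenyl)-4H-chromen-4-one
Conditions: NIS (1.05 equiv), CF3CO2H (10 mol %), MeCN, rt, dark
Reagents that add atoms: N-iodosuccinimide (NIS), O=C1CCC(=O)N1I
Why: Electrophilic aromatic iodination; ring A is far more activated than ring B, and in 5,7-dimethoxychromones attack goes to C-8 (between OMe and the ring oxygen) rather than C-6 (between two OMe groups).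

Step 3
Reactants: 4 resorcinol (benzene-1,3-diol); 5 2-(3-bromo-4-methoxyphenyl)acetic acid
Product: 7 3-(3-bromo-4-methoxyphenyl)-7-hydroxy-4H-chromen-4-one, via deoxybenzoin 6 (not isolated)
Conditions: BF3·OEt2 (as solvent), 85 °C, 2 h; then DMF, MsCl, 70 °C, 2 h; aqueous NaOAc work-up
Reagents that add atoms: N,N-dimethylformamide (DMF), CN(C)C=O
Why: BF3-mediated Friedel–Crafts C-acylation of resorcinol at C-4 gives the deoxybenzoin, whose methylene is formylated by the DMF/MsCl Vilsmeier-type reagent and cyclises through the ortho phenol with loss of dimethylamine (one-pot deoxybenzoin isoflavone synthesis).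

Step 4
Reactants: 7 3-(3-bromo-4-methoxyphenyl)-7-hydroxy-4H-chromen-4-one
Product: 8 7-hydroxy-3-[4-methoxy-3-(4,4,5,5-tetramethyl-1,3,2-dioxaborolan-2-yl)phenyl]-4H-chromen-4-one
Conditions: B2pin2 (1.5 equiv), Pd(dppf)Cl2 (5 mol %), KOAc (4 equiv), DMSO, 80 °C
Reagents that add atoms: bis(pinacolato)diboron (B2pin2), CC1(C)OB(OC1(C)C)B1OC(C)(C)C(C)(C)O1
Why: Miyaura borylation of the aryl bromide; the weak base KOAc prevents onward Suzuki homocoupling and tolerates the free phenol and the chromone.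

Step 5
Reactants: 3 8-iodo-5,7-dimethoxy-3-(4-methoxyphenyl)-4H-chromen-4-one; 8 7-hydroxy-3-[4-methoxy-3-(4,4,5,5-tetramethyl-1,3,2-dioxaborolan-2-yl)phenyl]-4H-chromen-4-one (1.3 equiv)
Product: 9 8-[5-(7-hydroxy-4-oxo-4H-chromen-3-yl)-2-methoxyphenyl]-5,7-dimethoxy-3-(4-methoxyphenyl)-4H-chromen-4-one
Conditions: Pd(OAc)2 (5 mol %), SPhos (10 mol %), K2CO3 (4 equiv), 1,4-dioxane/H2O (5:1), 90 °C; work-up at pH 5
Reagents that add atoms: none
Why: Suzuki–Miyaura coupling; the bulky, electron-rich SPhos ligand on zerovalent palladium allows oxidative addition into the di-ortho-substituted C–I bond and formation of the tri-ortho-substituted biaryl, while carbonate is mild enough to spare both pyranone rings, and no stereocentre is created.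

Step 6
Reactants: 9 8-[5-(7-hydroxy-4-oxo-4H-chromen-3-yl)-2-methoxyphenyl]-5,7-dimethoxy-3-(4-methoxyphenyl)-4H-chromen-4-one
Product: 10 5,7-dihydroxy-8-[2-hydroxy-5-(7-hydroxy-4-oxo-4H-chromen-3-yl)phenyl]-3-(4-hydroxyphenyl)-4H-chromen-4-one (target CNP0500144.0)
Conditions: BBr3 (12 equiv), CH2Cl2, −78 °C to rt, 24 h; then MeOH, H2O
Reagents that add atoms: none
Why: Lewis-acid cleavage of all four aryl methyl ethers by BBr3 (the chelated 5-OMe first), with aqueous hydrolysis of the aryl borates; the isoflavone cores and the biaryl bond are stable to these conditions.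

**Compound list**
1 | genistein, 5,7-dihydroxy-3-(4-hydroxyphenyl)-4H-chromen-4-one | O=c1c(-c2ccc(O)cc2)coc2cc(O)cc(O)c12 | starting material
2 | 5,7-dimethoxy-3-(4-methoxyphenyl)-4H-chromen-4-one | COc1ccc(-c2coc3cc(OC)cc(OC)c3c2=O)cc1 | intermediate
3 | 8-iodo-5,7-dimethoxy-3-(4-methoxyphenyl)-4H-chromen-4-one | COc1ccc(-c2coc3c(I)c(OC)cc(OC)c3c2=O)cc1 | intermediate
4 | resorcinol, benzene-1,3-diol | Oc1cccc(O)c1 | starting material
5 | 2-(3-bromo-4-methoxyphenyl)acetic acid | COc1ccc(CC(=O)O)cc1Br | starting material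
6 | deoxybenzoin, 2-(3-bromo-4-methoxyphenyl)-1-(2,4-dihydroxyphenyl)ethan-1-one | COc1ccc(CC(=O)c2ccc(O)cc2O)cc1Br | intermediate
7 | 3-(3-bromo-4-methoxyphenyl)-7-hydroxy-4H-chromen-4-one | COc1ccc(-c2coc3cc(O)ccc3c2=O)cc1Br | intermediate
8 | 7-hydroxy-3-[4-methoxy-3-(4,4,5,5-tetramethyl-1,3,2-dioxaborolan-2-yl)phenyl]-4H-chromen-4-one | COc1ccc(-c2coc3cc(O)ccc3c2=O)cc1B1OC(C)(C)C(C)(C)O1 | intermediate
9 | 8-[5-(7-hydroxy-4-oxo-4H-chromen-3-yl)-2-methoxyphenyl]-5,7-dimethoxy-3-(4-methoxyphenyl)-4H-chromen-4-one | COc1ccc(-c2coc3c(-c4cc(-c5coc6cc(O)ccc6c5=O)ccc4OC)c(OC)cc(OC)c3c2=O)cc1 | intermediate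
10 | 5,7-dihydroxy-8-[2-hydroxy-5-(7-hydroxy-4-oxo-4H-chromen-3-yl)phenyl]-3-(4-hydroxyphenyl)-4H-chromen-4-one | O=c1c(-c2ccc(O)c(-c3c(O)cc(O)c4c(=O)c(-c5ccc(O)cc5)coc34)c2)coc2cc(O)ccc12 | target

**Totals**
Total step count: 6. Longest linear sequence: 4 steps (steps 1, 2, 5, 6, or equally steps 3, 4, 5, 6).

**Steps most likely to fail, with fallbacks**

The first risk is step 2, where iodination could give the 6-iodo isomer, mixtures, or over-iodination on ring B. The fallback sets out from 2 and moves the iodination to a ring-opened phenol, where the free hydroxyl directs it.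
- Ring C of 2 is opened with aqueous NaOH in EtOH at reflux (retro-Claisen loss of C-2) to give the deoxybenzoin 1-(2-hydroxy-4,6-dimethoxyphenyl)-2-(4-methoxyphenyl)ethan-1-one F1.
- F1 is iodinated with benzyltrimethylammonium dichloroiodate and CaCO3 in CH2Cl2/MeOH, which goes ortho to the chelated free phenol, to give 1-(2-hydroxy-3-iodo-4,6-dimethoxyphenyl)-2-(4-methoxyphenyl)ethan-1-one F2.
- Ring C is closed again with N,N-dimethylformamide dimethyl acetal in toluene at 100 °C. The iodinated carbon next to the phenol becomes C-8, and the sequence comes back to the route at 3.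

The second risk is step 4, where the acidic 7-OH may cause protodebromination, O-borylation or a boronate that is hard to purify. The fallback sets out from 7 and changes the protecting-group plan.
- The 7-OH is capped with MeI and K2CO3 in acetone at reflux to give 3-(3-bromo-4-methoxyphenyl)-7-methoxy-4H-chromen-4-one F3.
- Miyaura borylation (B2pin2, Pd(dppf)Cl2, KOAc, dioxane, 90 °C) gives 7-methoxy-3-[4-methoxy-3-(4,4,5,5-tetramethyl-1,3,2-dioxaborolan-2-yl)phenyl]-4H-chromen-4-one F4.
- Suzuki coupling of the boronate with 3 (Pd(OAc)2, SPhos, K2CO3, dioxane/H2O) gives the pentamethyl ether 5,7-dimethoxy-8-[2-methoxy-5-(7-methoxy-4-oxo-4H-chromen-3-yl)phenyl]-3-(4-methoxyphenyl)-4H-chromen-4-one F5.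
- All five methyl ethers are cleaved with BBr3 in CH2Cl2, which comes back to the route at the target 10.

The third and most serious risk is step 5, a hindered coupling in which protodeboronation of 8 or reductive deiodination of 3 can win. The fallback sets out from 3 and reverses the polarity of the coupling, so that oxidative addition takes place at the unhindered C–Br bond of 7.
- 3 is borylated (B2pin2, KOAc, Pd(OAc)2, SPhos, dioxane, 100 °C) to 5,7-dimethoxy-3-(4-methoxyphenyl)-8-(4,4,5,5-tetramethyl-1,3,2-dioxaborolan-2-yl)-4H-chromen-4-one F6.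
- This boronate is coupled with bromide 7 under anhydrous conditions that suppress protodeboronation (Pd(OAc)2, SPhos, K3PO4, dioxane, 100 °C), which comes back to the route at 9.

**Further compounds**
F1 | step 2 | 1-(2-hydroxy-4,6-dimethoxyphenyl)-2-(4-methoxyphenyl)ethan-1-one | COc1ccc(CC(=O)c2c(O)cc(OC)cc2OC)cc1
F2 | step 2 | 1-(2-hydroxy-3-iodo-4,6-dimethoxyphenyl)-2-(4-methoxyphenyl)ethan-1-one | COc1ccc(CC(=O)c2c(O)c(I)c(OC)cc2OC)cc1
F3 | step 4 | 3-(3-bromo-4-methoxyphenyl)-7-methoxy-4H-chromen-4-one | COc1ccc(-c2coc3cc(OC)ccc3c2=O)cc1Br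
F4 | step 4 | 7-methoxy-3-[4-methoxy-3-(4,4,5,5-tetramethyl-1,3,2-dioxaborolan-2-yl)phenyl]-4H-chromen-4-one | COc1ccc(-c2coc3cc(OC)ccc3c2=O)cc1B1OC(C)(C)C(C)(C)O1
F5 | step 4 | 5,7-dimethoxy-8-[2-methoxy-5-(7-methoxy-4-oxo-4H-chromen-3-yl)phenyl]-3-(4-methoxyphenyl)-4H-chromen-4-one | COc1ccc(-c2coc3c(-c4cc(-c5coc6cc(OC)ccc6c5=O)ccc4OC)c(OC)cc(OC)c3c2=O)cc1
F6 | step 5 | 5,7-dimethoxy-3-(4-methoxyphenyl)-8-(4,4,5,5-tetramethyl-1,3,2-dioxaborolan-2-yl)-4H-chromen-4-one | COc1ccc(-c2coc3c(B4OC(C)(C)C(C)(C)O4)c(OC)cc(OC)c3c2=O)cc1
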